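**Retrosynthetic overview**
1. Feature: O10 stands on the convex face of cyclobutane B at quaternary C9, γ to the carboxyl carbon C11 of butenolide D. Rings A (C1-C2-C3-C9-C13) and C (C4 to C8) fold to the same concave face of B, so convex-face additions that build this cis-syn-cis core leave a hydrogen exactly where O10 belongs.
2. Endgame: target ⇒ Mitsunobu inversion at C1 ⇒ Luche reduction ⇒ C12=C13 dehydrogenation ⇒ keto lactone 36 ⇒ (C9-H to C9-O10, ring D) keto acid 34. C14 is already on C12 in 34, because later a lactone enolate could not be made beside the C1 ketone and the C5 acetate.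
3. 34 ⇒ C13 alkylation of tricyclic ketone 21 ⇒ Dieckmann closure C13→C1 (ring A) of diester 18. Its two arms are endo because the C3 methyl and H9 were each added last, from the convex face.
4. 18 ⇒ cyclobutanone 6 ⇒ head-to-head [2+2] photocycloaddition of allene to (S)-4-silyloxycyclopentenone 1, which builds ring B on ring C and relays C5 to C4 and C8. C7 stays trigonal until ring A is closed, then takes OH from the convex face.
5. Order of rings: C (in 1), B (step 1), A (step 10), D (step 19).

Key step: step 19

Numbering (used for all intermediates): C1 tigloyloxy CH, C2 CH2, C3 quaternary (CH3), C4 CH, C5 CHOAc, C6 CH2, C7 C(OH)CH3, C8 CH, C9 quaternary (O10), C11 lactone C=O, C12 (bears C14H2OAc), C13. "Exo" means the convex face (H4, H8, C3-CH3, H9/O10); "endo" means the concave face.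
Assumption: C12 is carried as an epimer mixture from step 14 to step 19 (no descriptor in the SMILES) and 14 as an E/Z mixture, because both elements vanish later; both enantiomers of 1 are articles of commerce.

**Step 1**
Reactants: 1 (S)-4-(tert-butyldimethylsilyloxy)cyclopent-2-en-1-one; 2 allene
Product: 3 head-to-head photoadduct (cis-fused bicyclo[3.2.0]heptane: C7 ketone; C9=CH2; C3H2; OTBS H4 H8 exo)
Conditions: hν (Hg lamp, Pyrex), excess 2, CH2Cl2, −78 °C
Reagents that add atoms: allene 2, C=C=C
Why: Enone-allene [2+2] photocycloaddition, in which the triplet enone adds allene head-to-head so that the central allene carbon (C9) bonds to the α-carbon C8 and a CH2 terminus (C3) to the β-carbon C4, the five-membered ring allows only a cis B/C fusion, and attack anti to the C5 silyloxy group puts OTBS, H4 and H8 on one face.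

**Step 2**
Reactants: 3 photoadduct
Product: 4 C7 ethylene ketal of 3
Conditions: (Me3SiOCH2)2, Me3SiOTf (5 mol %), CH2Cl2, −78 → −30 °C; pyridine quench
Reagents that add atoms: 1,2-bis(trimethylsilyloxy)ethane, C[Si](C)(C)OCCO[Si](C)(C)C
Why: Noyori acetalisation works cold and without protic acid, so the β-silyloxy ketone does not lose silanol and the alkene does not move, and masking C7 is needed because a free C7 ketone beside the coming C9 ketone would be a strained β-diketone open to retro-Claisen cleavage.

**Step 3**
Reactants: 4 ketal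
Product: 6 cyclobutanone (C9 ketone; C7 ketal; 5-exo-OTBS), via secondary ozonide 5 (not isolated)
Conditions: O3, CH2Cl2, −78 °C; then Me2S, −78 °C → rt
Reagents that add atoms: ozone, [O-][O+]=O
Why: Ozonolysis with reductive work-up cleaves the only C=C bond to the ketone and touches no stereocentre.

**Step 4**
Reactants: 6 cyclobutanone; 7 methyl bromoacetate
Product: 9 monoalkylated cyclobutanone (3-exo-CH2CO2Me; H3 endo), via lithium enolate 8 (not isolated)
Conditions: LiN(iPr)2, THF, −78 °C; then 7, DMPU, −78 → −40 °C
Reagents that add atoms: methyl bromoacetate 7, COC(=O)CBr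
Why: Kinetic enolate alkylation, in which deprotonation occurs at the C3 methylene because a C8=C9 enolate would place a double bond at the ring fusion, and the electrophile enters from the convex face (this centre is reset in step 5).

**Step 5**
Reactants: 9 monoalkylated cyclobutanone; 10 iodomethane
Product: 12 C3-quaternary cyclobutanone (3-exo-CH3; 3-endo-CH2CO2Me), via potassium enolate 11 (not isolated)
Conditions: KN(SiMe3)2, THF, −78 °C; then 10, −78 → −20 °C
Reagents that add atoms: iodomethane 10, CI
Why: Second enolate alkylation, in which the cyclobutanone α-hydrogen on C3 is several pK units more acidic than the ester α-hydrogens so that proton transfer funnels everything to 11, and iodomethane attacks the planar enolate from the convex face, making the methyl exo and pushing the C2-C1 arm to the concave face.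

**Step 6**
Reactants: 12 C3-quaternary cyclobutanone; 13 trimethyl phosphonoacetate
Product: 14 C9 alkylidene acetate (C9=C13H-CO2Me; E/Z mixture)
Conditions: 13, NaH, THF, 0 °C → reflux
Reagents that add atoms: trimethyl phosphonoacetate 13, COC(=O)CP(=O)(OC)OC
Why: Horner-Wadsworth-Emmons olefination, in which relief of angle strain keeps even the α-quaternary cyclobutanone reactive toward the phosphonate anion, C8 cannot epimerise in the cis-fused bicycle, and the alkene geometry is without consequence.

**Step 7**
Reactants: 14 alkylidene acetate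
Product: 15 diester (H9 exo; C13H2CO2Me endo and cis to the C2 arm)
Conditions: H2 (4 bar), 10% Pd/C, EtOAc, rt
Reagents that add atoms: none
Why: Heterogeneous syn-hydrogenation, in which the alkene can lie on the catalyst only with its convex face because ring C and the C3 acetate arm close the concave one, so H9 is delivered exo and the C13 arm swings endo.

**Step 8**
Reactants: 15 diester
Product: 16 C7 keto diester
Conditions: PPTS (cat.), acetone/H2O 10:1, 55 °C
Reagents that add atoms: water, O
Why: Mild acid-catalysed acetal hydrolysis that the secondary TBS ether and the methyl esters survive, while C8 cannot epimerise because only the cis fusion is possible.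

**Step 9**
Reactants: 16 keto diester; 17 dibromomethane
Product: 18 C7 methylidene diester
Conditions: Zn, 17, TiCl4, THF/CH2Cl2, 0 °C → rt
Reagents that add atoms: dibromomethane 17, BrCBr
Why: Lombardo methylenation, whose non-basic gem-dimetallic reagent attacks ketones but not esters and does not trigger β-elimination of the C5 silyloxy group as a basic ylide could, and which keeps C7 trigonal so that nothing points into the cavity while ring A is built.

**Step 10**
Reactants: 18 methylidene diester
Product: 20 cis-syn-cis tricyclic β-keto ester (C1 ketone; 13-exo-CO2Me; keto/enol mixture), via sodium enolate 19 (not isolated)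
Conditions: NaH (2.2 equiv), MeOH (cat.), THF, reflux; then 1 M HCl, 0 °C
Reagents that add atoms: none
Why: Dieckmann condensation under equilibrating conditions, in which the two arms are cis and endo on the C3-C9 bond so that only ring A on the concave face can form, and of the two possible β-keto esters the one enolised at C13, away from quaternary C3, is the thermodynamic sink as with 3,3-disubstituted adipates, so C13 attacks C1.

**Step 11**
Reactants: 20 β-keto ester
Product: 21 tricyclic ketone (C1 ketone; C13H2; C7=CH2; 5-exo-OTBS)
Conditions: LiCl, H2O, DMSO, 140 °C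
Reagents that add atoms: none
Why: Krapcho demethoxycarbonylation (chloride takes the ester methyl and the β-keto carboxylate loses CO2) removes the auxiliary ester under neutral conditions, avoiding the acid that an exocyclic alkene next to a cyclobutane would not tolerate.

**Step 12**
Reactants: 21 tricyclic ketone; 22 benzyl bromoacetate
Product: 24 keto benzyl ester (13-exo-CH2CO2Bn cis to H9; H13 endo), via lithium enolate 23 (not isolated)
Conditions: LiN(iPr)2, THF, −78 °C; then 22, DMPU, −78 → −30 °C
Reagents that add atoms: benzyl bromoacetate 22, O=C(CBr)OCc1ccccc1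
Why: Kinetic enolate alkylation, in which the amide base removes the exo hydrogen on C13 because C2 is neopentyl and its exo hydrogen is flanked by the exo C3 methyl, and the bromide is attacked from the convex face of ring A, giving the exo C12-C11 arm that is also the thermodynamic epimer.

**Step 13**
Reactants: 24 keto benzyl ester
Product: 25 C1 silyl enol ether (C1(OTBS)=C2)
Conditions: TBSOTf, Et3N, CH2Cl2, 0 °C
Reagents that add atoms: tert-butyldimethylsilyl triflate, CC(C)(C)[Si](C)(C)OS(=O)(=O)C(F)(F)F
Why: Soft enolisation and O-silylation mask the C1 ketone, triethylamine reaching only the exo hydrogen on C2 because H13 is buried in the cavity, so C13 is untouched and the benzyl ester is inert.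

**Step 14**
Reactants: 25 silyl enol ether; 26 formaldehyde (monomer from cracked paraformaldehyde)
Product: 28 C12 hydroxymethyl ester (C14H2OH; C12 epimers), via lithium ester enolate 27 (not isolated)
Conditions: LiN(iPr)2, THF, −78 °C; then 26 (gas); AcOH quench
Reagents that add atoms: formaldehyde 26, C=O
Why: Ester enolate aldol addition to formaldehyde brings in C14 at the one stage where no ketone, acetate or free hydroxyl competes for the base, and the C12 epimer mixture is harmless because C12 becomes trigonal in step 20.

**Step 15**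
Reactants: 28 hydroxymethyl ester
Product: 29 keto diol (C1 ketone; 5-exo-OH; C14H2OH)
Conditions: 48% aq HF, MeCN, 0 °C
Reagents that add atoms: none
Why: Acidic fluoride desilylation cleaves the enol ether back to the ketone and the C5 silyl ether in one operation without base, so neither retro-aldol loss of C14 nor epimerisation at C13 is expected.

**Step 16**
Reactants: 29 keto diol; 30 acetic anhydride
Product: 31 diacetate (5-exo-OAc; C14H2OAc; C7=CH2)
Conditions: 30, pyridine, DMAP (cat.), CH2Cl2, 0 °C → rt
Reagents that add atoms: acetic anhydride 30, CC(=O)OC(C)=O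
Why: DMAP-catalysed acylation of the primary and the secondary hydroxyl, needing no selectivity because the tertiary alcohol does not yet exist, with pyridine too weak a base to eliminate the β-acetoxy ester.

**Step 17**
Reactants: 31 diacetate
Product: 33 tertiary alcohol (7-exo-OH; 7-endo-CH3), via C7 hydroperoxide 32 (not isolated)
Conditions: Co(acac)2 (20 mol %), PhSiH3, O2 (1 atm), THF, rt; then PPh3
Reagents that add atoms: dioxygen, O=O
Why: Mukaiyama hydration (hydrogen-atom transfer from a cobalt hydride to the CH2 terminus, then capture of the tertiary C7 radical by O2), in which ring A closes the concave face so that oxygen arrives exo and the new methyl ends endo, and trapping by O2 outruns opening of the cyclobutylcarbinyl radical.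

**Step 18**
Reactants: 33 tertiary alcohol
Product: 34 cis-syn-cis tricyclic C1 keto acid (H9 exo; 13-exo-CH(CH2OAc)CO2H; 5-exo-OAc; 7-exo-OH)
Conditions: H2 (1 atm), 10% Pd/C, EtOAc, rt
Reagents that add atoms: none
Why: Hydrogenolysis of the benzyl ester frees the C11 acid under neutral conditions without touching acetates, ketone or tertiary alcohol, no alkene being left in the molecule.

**Step 19**
Reactants: 34 keto acid
Product: 36 tetracyclic keto lactone (O10 exo on C9; ring D cis-fused to ring A; H13 endo; C12 epimers), via C9 hydroxy acid 35 (not isolated)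
Conditions: (S,S)-Mn(OTf)2(pdp) (3 × 1 mol %; pdp = N,N'-bis(2-pyridylmethyl)-2,2'-bipyrrolidine), 30% aq H2O2 (2 equiv, syringe pump), (CF3)2CHOH, 0 °C
Reagents that add atoms: hydrogen peroxide, OO
Why: The C11 carboxylate of 34 binds the divalent manganese centre next to the peroxide site and assists O-O heterolysis, giving a high-valent oxo-carboxylato species whose oxo ligand can reach only the γ C-H bond on the same face of ring A as the side chain, H9, through a seven-membered transition state. Hydrogen abstraction and in-cage rebound place OH on C9 with retention (35), and O10 then closes ring D by 5-exo-trig attack on C11 (direct carboxylate transfer to the C9 radical would give the same lactone). The closest known reaction type is the carboxylic-acid-directed γ-C-H lactonisation with manganese or iron aminopyridine catalysts and H2O2, applied here to a tertiary cyclobutane C-H. The new stereocentre C9 is substrate-controlled, because H9 was set on the convex face in step 7 and is replaced with retention, and the exo arm on C13 can only close a cis A/D junction, so the catalyst configuration is not the source of stereocontrol. The step needs C9-H to win over C4-H, C8-H and the methylenes, and this is secured because C1 is a ketone (no second γ hydrogen, C2-H and C13-H deactivated), because C4-H, C5-H, C6-H, C8-H and C14-H lie at or next to acetoxy or hydroxy carbons made still poorer by hydrogen bonding to the solvent, and because none of them is within reach of the bound oxidant. Slow peroxide addition at 0 °C without added strong acid limits Baeyer-Villiger attack on C1 and ionisation of the C7 alcohol.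

**Step 20**
Reactants: 36 keto lactone
Product: 37 butenolide ketone (C12=C13; C1 ketone; C14H2OAc)
Conditions: IBX (3 equiv), DMSO, 75 °C
Reagents that add atoms: none
Why: IBX dehydrogenation of a ketone through its enol, in which C3 and C9 carry no hydrogen so that C13-C12 is the only α,β pair that can be desaturated, the tetrasubstituted alkene gains conjugation to C1 and C11 and relieves the H13/C7-methyl contact, acetates and the tertiary alcohol are inert, and both C12 epimers converge.

**Step 21**
Reactants: 37 butenolide ketone
Product: 38 C1 endo allylic alcohol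
Conditions: NaBH4, CeCl3·7H2O, MeOH/CH2Cl2, −78 °C
Reagents that add atoms: none
Why: Luche reduction gives 1,2-addition to the enone carbonyl without conjugate reduction or lactone attack, and since the concave face of C1 looks at C6 of ring C the hydride comes from the convex face and the hydroxyl ends endo.

**Step 22**
Reactants: 38 endo allylic alcohol; 39 tiglic acid
Product: 40 target CNP0210373.1
Conditions: 39, PPh3, DIAD, toluene, 0 °C → rt
Reagents that add atoms: tiglic acid 39, C/C=C(\C)C(=O)O
Why: Mitsunobu esterification, in which the activated endo oxygen leaves into the cavity while tiglate attacks C1 from the open convex face (SN2, inversion) to give the exo ester, the tertiary C7 hydroxyl cannot be activated, the E geometry of the acid is kept, and SN2' attack is blocked because C12 is fully substituted.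

**Compound list**
1 | (S)-4-(tert-butyldimethylsilyloxy)cyclopent-2-en-1-one | O=C1C=C[C@@H](O[Si](C)(C)C(C)(C)C)C1 | starting material
2 | allene (propa-1,2-diene) | C=C=C | starting material
3 | head-to-head photoadduct, 4-exo-(TBSO)-7-methylidenebicyclo[3.2.0]heptan-2-one | C1[C@@H]2[C@@H](O[Si](C)(C)C(C)(C)C)CC(=O)[C@@H]2C1=C | intermediate
4 | C7 ethylene ketal of 3 | C1[C@@H]2[C@@H](O[Si](C)(C)C(C)(C)C)CC3(OCCO3)[C@@H]2C1=C | intermediate
5 | secondary ozonide (spiro-1,2,4-trioxolane at C9) | C1[C@@H]2[C@@H](O[Si](C)(C)C(C)(C)C)CC3(OCCO3)[C@@H]2C14OCOO4 | intermediate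
6 | cyclobutanone (C9 ketone, C7 ketal) | C1[C@@H]2[C@@H](O[Si](C)(C)C(C)(C)C)CC3(OCCO3)[C@@H]2C1=O | intermediate
7 | methyl bromoacetate | COC(=O)CBr | starting material
8 | lithium C3=C9 enolate of 6 | [Li]OC1=C[C@@H]2[C@@H](O[Si](C)(C)C(C)(C)C)CC3(OCCO3)[C@@H]21 | intermediate
9 | 3-exo-(methoxycarbonylmethyl) cyclobutanone | COC(=O)C[C@H]1[C@@H]2[C@@H](O[Si](C)(C)C(C)(C)C)CC3(OCCO3)[C@@H]2C1=O | intermediate
10 | iodomethane | CI | starting material
11 | potassium enolate of 9 | [K]OC1=C(CC(=O)OC)[C@@H]2[C@@H](O[Si](C)(C)C(C)(C)C)CC3(OCCO3)[C@@H]21 | intermediate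
12 | C3-quaternary cyclobutanone (exo CH3, endo CH2CO2Me) | COC(=O)C[C@]1(C)[C@@H]2[C@@H](O[Si](C)(C)C(C)(C)C)CC3(OCCO3)[C@@H]2C1=O | intermediate
13 | trimethyl phosphonoacetate | COC(=O)CP(=O)(OC)OC | starting material
14 | C9 alkylidene acetate (E/Z) | COC(=O)C[C@]1(C)[C@@H]2[C@@H](O[Si](C)(C)C(C)(C)C)CC3(OCCO3)[C@@H]2C1=CC(=O)OC | intermediate
15 | diester, H9 exo, both arms endo | COC(=O)C[C@]1(C)[C@@H]2[C@@H](O[Si](C)(C)C(C)(C)C)CC3(OCCO3)[C@@H]2[C@@H]1CC(=O)OC | intermediate
16 | C7 keto diester | COC(=O)C[C@]1(C)[C@@H]2[C@@H](O[Si](C)(C)C(C)(C)C)CC(=O)[C@@H]2[C@@H]1CC(=O)OC | intermediate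
17 | dibromomethane | BrCBr | starting material
18 | C7 methylidene diester | COC(=O)C[C@]1(C)[C@@H]2[C@@H](O[Si](C)(C)C(C)(C)C)CC(=C)[C@@H]2[C@@H]1CC(=O)OC | intermediate
19 | sodium enolate of 20 | COC(=O)C1=C(O[Na])C[C@]2(C)[C@@H]3[C@@H](O[Si](C)(C)C(C)(C)C)CC(=C)[C@@H]3[C@@H]21 | intermediate
20 | cis-syn-cis tricyclic β-keto ester | O=C1C[C@]2(C)[C@@H]3[C@@H](O[Si](C)(C)C(C)(C)C)CC(=C)[C@@H]3[C@@H]2[C@H]1C(=O)OC | intermediate
21 | tricyclic ketone | O=C1C[C@]2(C)[C@@H]3[C@@H](O[Si](C)(C)C(C)(C)C)CC(=C)[C@@H]3[C@@H]2C1 | intermediate
22 | benzyl bromoacetate | O=C(CBr)OCc1ccccc1 | starting material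
23 | lithium C1=C13 enolate of 21 | C1=C(O[Li])C[C@]2(C)[C@@H]3[C@@H](O[Si](C)(C)C(C)(C)C)CC(=C)[C@@H]3[C@@H]21 | intermediate
24 | keto benzyl ester (13-exo arm) | O=C1C[C@]2(C)[C@@H]3[C@@H](O[Si](C)(C)C(C)(C)C)CC(=C)[C@@H]3[C@@H]2[C@H]1CC(=O)OCc1ccccc1 | intermediate
25 | C1(OTBS)=C2 silyl enol ether | CC(C)(C)[Si](C)(C)OC1=C[C@]2(C)[C@@H]3[C@@H](O[Si](C)(C)C(C)(C)C)CC(=C)[C@@H]3[C@@H]2[C@H]1CC(=O)OCc1ccccc1 | intermediate
26 | formaldehyde | C=O | starting material
27 | lithium enolate of the benzyl ester | CC(C)(C)[Si](C)(C)OC1=C[C@]2(C)[C@@H]3[C@@H](O[Si](C)(C)C(C)(C)C)CC(=C)[C@@H]3[C@@H]2[C@H]1C=C(O[Li])OCc1ccccc1 | intermediate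
28 | C12 hydroxymethyl ester | CC(C)(C)[Si](C)(C)OC1=C[C@]2(C)[C@@H]3[C@@H](O[Si](C)(C)C(C)(C)C)CC(=C)[C@@H]3[C@@H]2[C@H]1C(CO)C(=O)OCc1ccccc1 | intermediate
29 | keto diol | O=C1C[C@]2(C)[C@@H]3[C@@H](O)CC(=C)[C@@H]3[C@@H]2[C@H]1C(CO)C(=O)OCc1ccccc1 | intermediate
30 | acetic anhydride | CC(=O)OC(C)=O | starting material
31 | diacetate | O=C1C[C@]2(C)[C@@H]3[C@@H](OC(C)=O)CC(=C)[C@@H]3[C@@H]2[C@H]1C(COC(C)=O)C(=O)OCc1ccccc1 | intermediate
32 | C7 exo hydroperoxide | O=C1C[C@]2(C)[C@@H]3[C@@H](OC(C)=O)C[C@@](C)(OO)[C@@H]3[C@@H]2[C@H]1C(COC(C)=O)C(=O)OCc1ccccc1 | intermediate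
33 | tertiary alcohol benzyl ester | O=C1C[C@]2(C)[C@@H]3[C@@H](OC(C)=O)C[C@@](C)(O)[C@@H]3[C@@H]2[C@H]1C(COC(C)=O)C(=O)OCc1ccccc1 | intermediate
34 | cis-syn-cis tricyclic C1 keto acid (key-step precursor) | O=C1C[C@]2(C)[C@@H]3[C@@H](OC(C)=O)C[C@@](C)(O)[C@@H]3[C@@H]2[C@H]1C(COC(C)=O)C(=O)O | intermediate
35 | C9 exo hydroxy acid | O=C1C[C@]2(C)[C@@H]3[C@@H](OC(C)=O)C[C@@](C)(O)[C@@H]3[C@]2(O)[C@H]1C(COC(C)=O)C(=O)O | intermediate
36 | tetracyclic keto lactone (key-step product) | O=C1C[C@]2(C)[C@@H]3[C@@H](OC(C)=O)C[C@@](C)(O)[C@@H]3[C@@]23OC(=O)C(COC(C)=O)[C@@H]13 | intermediate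
37 | butenolide ketone | O=C1C[C@]2(C)[C@@H]3[C@@H](OC(C)=O)C[C@@](C)(O)[C@@H]3[C@@]23OC(=O)C(COC(C)=O)=C13 | intermediate
38 | C1 endo allylic alcohol | O[C@@H]1C[C@]2(C)[C@@H]3[C@@H](OC(C)=O)C[C@@](C)(O)[C@@H]3[C@@]23OC(=O)C(COC(C)=O)=C13 | intermediate
39 | tiglic acid | C/C=C(\C)C(=O)O | starting material
40 | CNP0210373.1 | C/C=C(\C)C(=O)O[C@H]1C[C@]2(C)[C@@H]3[C@@H](OC(C)=O)C[C@@](C)(O)[C@@H]3[C@@]23OC(=O)C(COC(C)=O)=C13 | target

Total step count: 22. Longest linear sequence: 22 steps (from 1; all other components are bought).

**Steps most likely to fail**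

1. **Step 19.** The tertiary cyclobutane C-H has high s-character and lies β to the C1 ketone. Hydrogen abstraction may therefore be slower than catalyst decay and peroxide disproportionation. Stray oxidation at C8-H or Baeyer-Villiger insertion at C1 may also take over.
   Fallback (radical relay instead of a metal-oxo), from 34 back to 36:
   - The C7 hydroxyl is covered (Et3SiOTf, 2,6-lutidine; aqueous work-up frees the silyl ester) to give the C7 triethylsilyl ether acid F1.
   - Carbonyldiimidazole and then NH3 give the primary amide F2.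
   - PhI(OAc)2/I2 under visible light generates the amidyl radical, which takes H9 by 1,5-hydrogen transfer through a six-membered transition state (Hofmann-Löffler-Freytag-type).
   - The oxidised C9 centre is captured by the amide oxygen on the only face the arm can reach, giving the iminolactone F3.
   - Aqueous acetic acid hydrolyses C=NH and the silyl ether to 36.

2. **Step 22.** The oxyphosphonium ion may form poorly at the buried endo hydroxyl. The weak acidity of tiglic acid may let elimination or acetyl migration from O14 compete with displacement.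
   Fallback (isolated sulfonate and naked carboxylate), from 38 back to 40:
   - The small reagent MsCl with Et3N at −20 °C gives the endo mesylate F4.
   - Cesium tiglate (39, Cs2CO3) in DMF displaces it from the convex face with inversion.

3. **Step 20.** Enolisation toward C13 may be slow because H13 is shielded by the endo C7 methyl. Thermal loss of acetic acid from C14 is a second risk.
   Fallback (preformed enol derivative and metal-mediated β-hydride loss), from 36 back to 37:
   - Equilibrating silylation (Me3SiI, (Me3Si)2NH, CH2Cl2, −20 °C → rt) gives the more substituted C1=C13 silyl enol ether with C7-OSiMe3, F5.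
   - Saegusa-Ito oxidation with Pd(OAc)2 in MeCN removes H12.
   - Mild acidic work-up frees the C7 alcohol.

**Further compounds**
F1 | step 19 | C7 triethylsilyl ether of acid 34 | O=C1C[C@]2(C)[C@@H]3[C@@H](OC(C)=O)C[C@@](C)(O[Si](CC)(CC)CC)[C@@H]3[C@@H]2[C@H]1C(COC(C)=O)C(=O)O
F2 | step 19 | primary amide of F1 | O=C1C[C@]2(C)[C@@H]3[C@@H](OC(C)=O)C[C@@](C)(O[Si](CC)(CC)CC)[C@@H]3[C@@H]2[C@H]1C(COC(C)=O)C(N)=O
F3 | step 19 | iminolactone (C9-O10 closed, C11=NH) | O=C1C[C@]2(C)[C@@H]3[C@@H](OC(C)=O)C[C@@](C)(O[Si](CC)(CC)CC)[C@@H]3[C@@]23OC(=N)C(COC(C)=O)[C@@H]13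
F4 | step 22 | C1 endo mesylate of 38 | CS(=O)(=O)O[C@@H]1C[C@]2(C)[C@@H]3[C@@H](OC(C)=O)C[C@@](C)(O)[C@@H]3[C@@]23OC(=O)C(COC(C)=O)=C13
F5 | step 20 | C1=C13 trimethylsilyl enol ether with C7-OSiMe3 | C[Si](C)(C)OC=1C[C@]2(C)[C@@H]3[C@@H](OC(C)=O)C[C@@](C)(O[Si](C)(C)C)[C@@H]3[C@@]23OC(=O)C(COC(C)=O)C=13
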